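Does raising the nucleophile from the south charge to the north-west charge change how much electrophile reacts?

the same everywhere: electrophile 10 mM; gas 0.42 mM (held)
- zeta: nucleophile 1.1 equiv; run made earlier
- alpha: nucleophile 2.3 equiv; run made earlier
- south: nucleophile 2.00 equiv; time 20 min
- north-west: nucleophile 3.00 equiv; time 20 min

| run | time / min | electrophile / % | target / % |
|---|---|---|---|
| zeta | 1.33 | 50.9 | 52.7 |
| zeta | 4.00 | 45.1 | 54.0 |
| zeta | 6.00 | 45.3 | 52.8 |
| zeta | 10.0 | 43.5 | 48.9 |
| zeta | 15.0 | 42.3 | 48.2 |
| alpha | 3.00 | 4.2 | 92.1 |
| alpha | 6.00 | 0 | 91.5 |
| alpha | 8.00 | 0 | 91.3 |
| alpha | 12.0 | 0 | 87.8 |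
| alpha | 15.0 | 0.7 | 83.4 |

(standard deviation of a reading: 1 percentage point)

- at the start none of free base is dissolved
- steps that have been proposed: electrophile + nucleophile <-> acid set free + target; nucleophile + acid set free <-> protonated nucleophile; acid set free + free base <-> salt of the base; gas <-> free base; target <-> isomer of the product

- part of the electrophile that has reacted at the end, south
- part of the electrophile that has reacted at the end, north-west
- what raising the equivalents of nucleophile from its lowest to its highest value here does to the part of the electrophile that has reacted (changes below 5 percentage points count as none) (it falls / it rises / no change)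

Reckon with the fraction of electrophile left, not with target: in the alpha run target sinks from 91.5% to 83.4% while electrophile reads 0% and then 0.7%. Each electrophile that reacts sets acid free, and that acid can take a second nucleophile as protonated nucleophile. So fold the charges into one number, the cover: c(nucleophile) over 2 c(electrophile) at the start, 1.00 for south. If each acid set free takes a nucleophile, then below one nucleophile is the limiting reagent, and the fraction left should stall near one minus the cover. For zeta, a cover of 0.550 gives 45.0%, and the reading at 4.00 min is 45.1%.

One number is not enough, though. The last zeta reading, 42.3%, lies 2.7 percentage points below that reckoned stall, beyond the scatter. The cover also carries no time: alpha, at 1.15, still reads 4.2% at 3.00 min and 0% at 6.00 min. With south at 1.00 and north-west at 1.50, each run for 20 min, I expect a rest under 5 points in south and none in north-west, so no change.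

The forecast gives 99% and 100% and differs from me on the trend, it rises: “Conversion therefore rises across the range, from about 58% to 100%”.

The flask gives 98.0% in south and >99.9% in north-west, a change of 2 points: no change.

    electrophile + nucleophile ⇌ acid set free + target (K = 4.00, k = 2.70 M⁻¹ s⁻¹)
    nucleophile + acid set free ⇌ protonated nucleophile, settled at all times (K = 4.90 × 10⁵ M⁻¹)
    acid set free + free base ⇌ salt of the base (K = 9.80 × 10⁵ M⁻¹, k = 6.30 M⁻¹ s⁻¹)
    gas ⇌ free base, rate k4*(csat - [free base]) (kL = 0.110 s⁻¹)
    target ⇌ isomer of the product (K = 1.80, k = 2.10 × 10⁻⁴ s⁻¹)

South, at a cover of 1.00, ends with 2.0% of its electrophile and 2.6% of its nucleophile. The neighbour of south with 1.20 equiv has a cover of 0.600, which reckons 40.0% of the electrophile left. At 20.0 min that neighbour holds 0.61% of its nucleophile and 37.5% of its electrophile.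

The numbers in the tables are simulated for substances that don't exist, noise included.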